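Ring A of the chromanone (C4a, C5, C6, C7, C8, C8a) carries oxygen at C5, C7 and C8a alternating with carbon substituents at C6 and C8; this pattern is cut back to a vinylketene and an ynol ether. In one thermal operation a 3-silyloxycyclobutenone bearing the complete (R)-octanoate side chain and 1-methoxy-5-methylhex-4-en-1-yne are fused into the hexasubstituted benzene, forming C6–C7 and C8–C8a, re-forming C4a–C8a, and leaving the three oxygens differentiated as free OH (C8a), OMe (C7) and silyl ether (C5). The pyranone ring is then grown from the C8a hydroxyl and the free C4a position.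

Key step: step 9

Remark: chromanone numbering is used for the ring atoms throughout, and ketene is assumed to be supplied as the gas from pyrolysis of acetone.

Step 1
Reactants: 1 (S)-4-benzyloxazolidin-2-one; 2 heptanoyl chloride
Product: 3 (S)-4-benzyl-3-heptanoyloxazolidin-2-one
Conditions: Et3N, 4-(dimethylamino)pyridine (cat.), CH2Cl2, 0 °C to rt
Reagents that add atoms: none
Why: N-acylation of the oxazolidinone by the acid chloride under nucleophilic catalysis is routine and leaves the auxiliary stereocentre untouched.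

Step 2
Reactants: 3 (S)-4-benzyl-3-heptanoyloxazolidin-2-one; 4 tert-butyl bromoacetate
Product: 6 tert-butyl (R)-3-[(S)-4-benzyl-2-oxooxazolidine-3-carbonyl]octanoate, via sodium Z-enolate 5 (not isolated)
Conditions: NaN(SiMe3)2, THF, −78 °C; then 4, −78 to −40 °C
Reagents that add atoms: none
Why: Evans alkylation, in which the chelated Z-enolate is attacked by the reactive α-bromo ester on the face opposite the benzyl group, sets the R side-chain stereocentre.

Step 3
Reactants: 6 tert-butyl (R)-3-[(S)-4-benzyl-2-oxooxazolidine-3-carbonyl]octanoate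
Product: 7 tert-butyl (R)-3-(hydroxymethyl)octanoate
Conditions: LiBH4, H2O (1 equiv), Et2O, 0 °C
Reagents that add atoms: none
Why: Reductive cleavage of the N-acyloxazolidinone with LiBH4 is much faster than reduction of the hindered tert-butyl ester, releases auxiliary 1 for recovery and does not touch the stereocentre.

Step 4
Reactants: 7 tert-butyl (R)-3-(hydroxymethyl)octanoate
Product: 8 tert-butyl (R)-3-formyloctanoate
Conditions: Dess–Martin periodinane, CH2Cl2, 0 °C to rt; used crude
Reagents that add atoms: none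
Why: Dess–Martin oxidation is fast and non-basic, so the α-stereocentre of the aldehyde should not epimerise and the γ-hydroxy ester has no time to lactonise.

Step 5
Reactants: 8 tert-butyl (R)-3-formyloctanoate
Product: 9 tert-butyl (R)-3-ethynyloctanoate
Conditions: dimethyl (1-diazo-2-oxopropyl)phosphonate, K2CO3, MeOH, 0 °C to rt
Reagents that add atoms: dimethyl (1-diazo-2-oxopropyl)phosphonate, CC(=O)C(=[N+]=[N-])P(=O)(OC)OC
Why: Seyferth–Gilbert homologation in its Ohira–Bestmann form turns α-branched aldehydes into terminal alkynes under mild carbonate conditions that the tert-butyl ester resists and that are expected to leave the α-stereocentre intact at low temperature.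

Step 6
Reactants: 9 tert-butyl (R)-3-ethynyloctanoate
Product: 12 tert-butyl (R)-3-[(triisopropylsilyloxy)ethynyl]octanoate, via lithium acetylide 10 (not isolated), via lithium ynolate 11 (not isolated)
Conditions: n-BuLi (1.0 equiv), THF, −78 °C; t-BuOOLi (from t-BuOOH and LiN(SiMe3)2), −78 to 0 °C; then i-Pr3SiOTf, −78 °C
Reagents that add atoms: tert-butyl hydroperoxide (used as its lithium salt), CC(C)(C)OO; triisopropylsilyl trifluoromethanesulfonate, CC(C)[Si](OS(=O)(=O)C(F)(F)F)(C(C)C)C(C)C
Why: Oxidation of a lithium acetylide to the ynolate by lithium tert-butyl peroxide and O-silylation with the bulky silyl triflate is the standard preparation of siloxyalkynes, and one equivalent of n-BuLi at −78 °C should remove the acetylenic proton before it can attack or enolise the hindered tert-butyl ester.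

Step 7
Reactants: 12 tert-butyl (R)-3-[(triisopropylsilyloxy)ethynyl]octanoate
Product: 13 tert-butyl (R)-3-[4-oxo-2-(triisopropylsilyloxy)cyclobut-1-en-1-yl]octanoate
Conditions: ketene (gas, excess), CH2Cl2, 0 °C to rt; concentrated and used without chromatography
Reagents that add atoms: ketene, C=C=O
Why: In the ketene–alkyne (2+2) cycloaddition the nucleophilic β-carbon of the siloxyalkyne attacks the ketene carbonyl carbon, so the side chain ends at C2 and the silyloxy group at C3 of the cyclobutenone, the known outcome for triisopropylsiloxyalkynes.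

Step 8
Reactants: 14 2-chloro-1,1-dimethoxyethane; 15 prenyl bromide (1-bromo-3-methylbut-2-ene)
Product: 17 1-methoxy-5-methylhex-4-en-1-yne, via sodium methoxyacetylide 16 (not isolated)
Conditions: NaNH2 (3 equiv), NH3 (l), −33 °C; then 15, −40 °C; distillation
Reagents that add atoms: none
Why: Sodium amide converts the chloroacetal into the alkoxyacetylide by two eliminations and deprotonation, and the acetylide is alkylated in the same flask by SN2 displacement at the primary carbon of the allylic bromide, the established one-pot route to 1-alkoxyalk-1-ynes.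

Step 9
Reactants: 13 tert-butyl (R)-3-[4-oxo-2-(triisopropylsilyloxy)cyclobut-1-en-1-yl]octanoate; 17 1-methoxy-5-methylhex-4-en-1-yne
Product: 22 tert-butyl (R)-3-[4-hydroxy-2-methoxy-3-(3-methylbut-2-en-1-yl)-6-(triisopropylsilyloxy)phenyl]octanoate, via silyloxyvinylketene 18 (not isolated), via 4-vinylcyclobutenone 19 (not isolated), via dienylketene 20 (not isolated), via cyclohexa-2,4-dienone 21 (not isolated)
Conditions: 17 (2 equiv), toluene, 80 °C then 110 °C, sealed tube
Reagents that add atoms: none
Why: Heating opens cyclobutenone 13 by 4π electrocyclic cleavage of C4a–C8a to vinylketene 18, whose ketene carbon (future C8a) is attacked by the nucleophilic β-carbon of ynol ether 17 (future C8), so that the (2+2) cycloaddition also joins C6 to the methoxy-bearing C7 and gives 19. A second 4π opening to dienylketene 20 and a 6π electrocyclisation that re-forms C4a–C8a give dienone 21, which enolises to phenol 22. This is the Danheiser benzannulation of cyclobutenone-derived vinylketenes with alkoxy- and siloxyalkynes, a known route to resorcinol derivatives. Ring A is closed by the thermal disrotatory 6π electrocyclic closure of the dienylketene, followed by aromatisation. No stereocentre is created, and the existing R centre is not acidic and sees only neutral thermal conditions. The one selectivity needed is the regiochemistry of the (2+2) step, which the polarisation of the ynol ether secures (β-carbon to ketene carbonyl), placing OMe at C7 between the side chain and the prenyl group and leaving OH at C8a, the silyl ether at C5 and H at C4a.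

Step 10
Reactants: 22 tert-butyl (R)-3-[4-hydroxy-2-methoxy-3-(3-methylbut-2-en-1-yl)-6-(triisopropylsilyloxy)phenyl]octanoate
Product: 23 tert-butyl (R)-3-[5-formyl-4-hydroxy-2-methoxy-3-(3-methylbut-2-en-1-yl)-6-(triisopropylsilyloxy)phenyl]octanoate
Conditions: MgCl2, Et3N, (CH2O)n, THF, reflux
Reagents that add atoms: paraformaldehyde (reacts as formaldehyde), C=O
Why: Magnesium-phenoxide-directed ortho-formylation (Casnati–Skattebøl type) delivers formaldehyde only ortho to the free hydroxyl, C4a is the single unsubstituted ring carbon, and the ester, silyl ether and prenyl group are inert to these conditions.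

Step 11
Reactants: 23 tert-butyl (R)-3-[5-formyl-4-hydroxy-2-methoxy-3-(3-methylbut-2-en-1-yl)-6-(triisopropylsilyloxy)phenyl]octanoate; 24 (S)-but-3-en-2-ol
Product: 25 tert-butyl (R)-3-[4-[(R)-but-3-en-2-yloxy]-5-formyl-2-methoxy-3-(3-methylbut-2-en-1-yl)-6-(triisopropylsilyloxy)phenyl]octanoate
Conditions: PPh3, diisopropyl azodicarboxylate, toluene, 0 °C to rt
Reagents that add atoms: none
Why: In the Mitsunobu etherification the acidic salicylaldehyde-type phenol displaces the activated secondary alcohol by SN2 with inversion, so the S alcohol gives the R ether carbon that becomes C2.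

Step 12
Reactants: 25 tert-butyl (R)-3-[4-[(R)-but-3-en-2-yloxy]-5-formyl-2-methoxy-3-(3-methylbut-2-en-1-yl)-6-(triisopropylsilyloxy)phenyl]octanoate
Product: 27 tert-butyl (R)-3-[(2R,3R)-7-methoxy-2,3-dimethyl-8-(3-methylbut-2-en-1-yl)-4-oxo-5-(triisopropylsilyloxy)chroman-6-yl]octanoate, via cis-chromanone 26 (not isolated)
Conditions: 3-(2,4,6-trimethylphenyl)-5,6,7,8-tetrahydro-4H-cyclohepta[d][1,3]thiazol-3-ium perchlorate (20 mol %), 1,8-diazabicyclo[5.4.0]undec-7-ene (40 mol %), 1,4-dioxane, 120 °C
Reagents that add atoms: none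
Why: In this N-heterocyclic-carbene-catalysed intramolecular hydroacylation of an unactivated terminal alkene the Breslow intermediate adds across the alkene in a concerted ene-type step (C4 to the internal carbon, the terminal carbon becoming the C3 methyl), C2 is carried in from 25, and C3, being α to the new ketone, should equilibrate under the amidine base to the more stable trans (2R,3R) arrangement.

Step 13
Reactants: 27 tert-butyl (R)-3-[(2R,3R)-7-methoxy-2,3-dimethyl-8-(3-methylbut-2-en-1-yl)-4-oxo-5-(triisopropylsilyloxy)chroman-6-yl]octanoate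
Product: 28 tert-butyl (R)-3-[(2R,3R)-5-hydroxy-7-methoxy-2,3-dimethyl-8-(3-methylbut-2-en-1-yl)-4-oxochroman-6-yl]octanoate
Conditions: Bu4NF, AcOH, THF, 0 °C
Reagents that add atoms: none
Why: Fluoride cleaves the aryl silyl ether, which is activated as a vinylogous silyl ester peri to the C4 carbonyl, and the acetic acid buffer keeps the medium from enolising C3 or opening the pyranone by retro-oxa-Michael reaction.

Step 14
Reactants: 28 tert-butyl (R)-3-[(2R,3R)-5-hydroxy-7-methoxy-2,3-dimethyl-8-(3-methylbut-2-en-1-yl)-4-oxochroman-6-yl]octanoate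
Product: 29 (R)-3-[(2R,3R)-5-hydroxy-7-methoxy-2,3-dimethyl-8-(3-methylbut-2-en-1-yl)-4-oxochroman-6-yl]octanoic acid
Conditions: 85% aq. H3PO4, toluene, rt
Reagents that add atoms: none
Why: Mild acidolysis of the tert-butyl ester by alkyl–oxygen cleavage with loss of isobutene should spare the prenyl alkene, which has no neighbouring free hydroxyl to cyclise onto, and cannot disturb the thermodynamically preferred trans-chromanone.

Compound list
1 | (S)-4-benzyloxazolidin-2-one | O=C1N[C@@H](Cc2ccccc2)CO1 | starting material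
2 | heptanoyl chloride | CCCCCCC(Cl)=O | starting material
3 | (S)-4-benzyl-3-heptanoyloxazolidin-2-one | CCCCCCC(=O)N1[C@@H](Cc2ccccc2)COC1=O | intermediate
4 | tert-butyl bromoacetate | CC(C)(C)OC(=O)CBr | starting material
5 | sodium Z-enolate of 3 (formed in the flask, not isolated) | CCCCC/C=C(\[O-])N1[C@@H](Cc2ccccc2)COC1=O.[Na+] | intermediate
6 | tert-butyl (R)-3-[(S)-4-benzyl-2-oxooxazolidine-3-carbonyl]octanoate | CCCCC[C@H](CC(=O)OC(C)(C)C)C(=O)N1[C@@H](Cc2ccccc2)COC1=O | intermediate
7 | tert-butyl (R)-3-(hydroxymethyl)octanoate | CCCCC[C@H](CC(=O)OC(C)(C)C)CO | intermediate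
8 | tert-butyl (R)-3-formyloctanoate | CCCCC[C@H](CC(=O)OC(C)(C)C)C=O | intermediate
9 | tert-butyl (R)-3-ethynyloctanoate | CCCCC[C@H](CC(=O)OC(C)(C)C)C#C | intermediate
10 | lithium acetylide of 9 (formed in the flask, not isolated) | CCCCC[C@H](CC(=O)OC(C)(C)C)C#C[Li] | intermediate
11 | lithium ynolate, tert-butyl (R)-3-(lithiooxyethynyl)octanoate (formed in the flask, not isolated) | CCCCC[C@H](CC(=O)OC(C)(C)C)C#CO[Li] | intermediate
12 | tert-butyl (R)-3-[(triisopropylsilyloxy)ethynyl]octanoate | CCCCC[C@H](CC(=O)OC(C)(C)C)C#CO[Si](C(C)C)(C(C)C)C(C)C | intermediate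
13 | tert-butyl (R)-3-[4-oxo-2-(triisopropylsilyloxy)cyclobut-1-en-1-yl]octanoate | CCCCC[C@H](CC(=O)OC(C)(C)C)C1=C(O[Si](C(C)C)(C(C)C)C(C)C)CC1=O | intermediate
14 | 2-chloro-1,1-dimethoxyethane | COC(CCl)OC | starting material
15 | prenyl bromide (1-bromo-3-methylbut-2-ene) | CC(C)=CCBr | starting material
16 | sodium methoxyacetylide (formed in the flask, not isolated) | COC#C[Na] | intermediate
17 | 1-methoxy-5-methylhex-4-en-1-yne | COC#CCC=C(C)C | intermediate
18 | silyloxyvinylketene, tert-butyl (R)-3-[1-oxo-3-(triisopropylsilyloxy)buta-1,3-dien-2-yl]octanoate (not isolated) | CCCCC[C@H](CC(=O)OC(C)(C)C)C(=C=O)C(=C)O[Si](C(C)C)(C(C)C)C(C)C | intermediate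
19 | 4-vinylcyclobutenone, tert-butyl (3R)-3-[2-methoxy-3-(3-methylbut-2-en-1-yl)-4-oxo-1-[1-(triisopropylsilyloxy)vinyl]cyclobut-2-en-1-yl]octanoate (ring carbon unassigned, not isolated) | CCCCC[C@H](CC(=O)OC(C)(C)C)C1(C(=C)O[Si](C(C)C)(C(C)C)C(C)C)C(OC)=C(CC=C(C)C)C1=O | intermediate
20 | dienylketene (isomer with the silyloxyvinyl group cis to the ketene, not isolated) | CCCCC[C@H](CC(=O)OC(C)(C)C)/C(C(=C)O[Si](C(C)C)(C(C)C)C(C)C)=C(OC)/C(CC=C(C)C)=C=O | intermediate
21 | cyclohexa-2,4-dienone tautomer of 22 (not isolated) | CCCCC[C@H](CC(=O)OC(C)(C)C)C1=C(O[Si](C(C)C)(C(C)C)C(C)C)CC(=O)C(CC=C(C)C)=C1OC | intermediate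
22 | tert-butyl (R)-3-[4-hydroxy-2-methoxy-3-(3-methylbut-2-en-1-yl)-6-(triisopropylsilyloxy)phenyl]octanoate | CCCCC[C@H](CC(=O)OC(C)(C)C)c1c(O[Si](C(C)C)(C(C)C)C(C)C)cc(O)c(CC=C(C)C)c1OC | intermediate
23 | tert-butyl (R)-3-[5-formyl-4-hydroxy-2-methoxy-3-(3-methylbut-2-en-1-yl)-6-(triisopropylsilyloxy)phenyl]octanoate | CCCCC[C@H](CC(=O)OC(C)(C)C)c1c(O[Si](C(C)C)(C(C)C)C(C)C)c(C=O)c(O)c(CC=C(C)C)c1OC | intermediate
24 | (S)-but-3-en-2-ol | C[C@H](O)C=C | starting material
25 | tert-butyl (R)-3-[4-[(R)-but-3-en-2-yloxy]-5-formyl-2-methoxy-3-(3-methylbut-2-en-1-yl)-6-(triisopropylsilyloxy)phenyl]octanoate | CCCCC[C@H](CC(=O)OC(C)(C)C)c1c(O[Si](C(C)C)(C(C)C)C(C)C)c(C=O)c(O[C@H](C)C=C)c(CC=C(C)C)c1OC | intermediate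
26 | cis-chromanone, the (2R,3S) C3 epimer of 27 (formed in the flask, equilibrated, not isolated) | CCCCC[C@H](CC(=O)OC(C)(C)C)c1c(O[Si](C(C)C)(C(C)C)C(C)C)c2c(c(CC=C(C)C)c1OC)O[C@H](C)[C@H](C)C2=O | intermediate
27 | tert-butyl (R)-3-[(2R,3R)-7-methoxy-2,3-dimethyl-8-(3-methylbut-2-en-1-yl)-4-oxo-5-(triisopropylsilyloxy)chroman-6-yl]octanoate | CCCCC[C@H](CC(=O)OC(C)(C)C)c1c(O[Si](C(C)C)(C(C)C)C(C)C)c2c(c(CC=C(C)C)c1OC)O[C@H](C)[C@@H](C)C2=O | intermediate
28 | tert-butyl (R)-3-[(2R,3R)-5-hydroxy-7-methoxy-2,3-dimethyl-8-(3-methylbut-2-en-1-yl)-4-oxochroman-6-yl]octanoate | CCCCC[C@H](CC(=O)OC(C)(C)C)c1c(O)c2c(c(CC=C(C)C)c1OC)O[C@H](C)[C@@H](C)C2=O | intermediate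
29 | (R)-3-[(2R,3R)-5-hydroxy-7-methoxy-2,3-dimethyl-8-(3-methylbut-2-en-1-yl)-4-oxochroman-6-yl]octanoic acid | CCCCC[C@H](CC(=O)O)c1c(O)c2c(c(CC=C(C)C)c1OC)O[C@H](C)[C@@H](C)C2=O | target

Total step count: 14. Longest linear sequence: 13 steps (steps 1–7 and 9–14); step 8 makes the second annulation partner.

Steps most likely to fail

Step 9 (benzannulation). The vinylketene may dimerise or acylate the phenol already formed faster than it adds the hindered, disubstituted ynol ether, or the crowded dienylketene may close slowly. The fallback introduces the prenyl group after the annulation and sets out from 13 and 14. Sodium methoxyacetylide 16 (NaNH2, NH3) would be protonated and distilled to give methoxyethyne F1, a much less hindered ketenophile. Heating 13 with F1 in toluene in a sealed tube should give tert-butyl (R)-3-[4-hydroxy-2-methoxy-6-(triisopropylsilyloxy)phenyl]octanoate F2. Tsuji–Trost O-allylation of F2 with methyl 2-methylbut-3-en-2-yl carbonate and Pd(PPh3)4 would give the 1,1-dimethylallyl ether tert-butyl (R)-3-[2-methoxy-4-(2-methylbut-3-en-2-yloxy)-6-(triisopropylsilyloxy)phenyl]octanoate F3. Aromatic Claisen rearrangement (toluene, 110 °C) to the ortho position not shielded by the silyl ether (C8) would return the route at 22.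

Step 12 (hydroacylation). Addition of the carbene to an aldehyde flanked by two ortho oxygen substituents may be slow, and hot basic conditions may erode C2 through ring opening and reclosure. The fallback builds the pyranone by aldol reaction and ether closure, sets out from 23 and replaces steps 11 and 12. EtMgBr (excess, THF, −78 °C) would add to the aldehyde to give tert-butyl (3R)-3-[4-hydroxy-5-(1-hydroxypropyl)-2-methoxy-3-(3-methylbut-2-en-1-yl)-6-(triisopropylsilyloxy)phenyl]octanoate F4. MnO2 (CH2Cl2) would oxidise the benzylic alcohol to tert-butyl (R)-3-[4-hydroxy-2-methoxy-3-(3-methylbut-2-en-1-yl)-5-propanoyl-6-(triisopropylsilyloxy)phenyl]octanoate F5. A boron aldol reaction with acetaldehyde (the enantiomer of diisopinocampheylboron triflate that gives the 2R,3S syn adduct, i-Pr2NEt, CH2Cl2, −78 °C) would give tert-butyl (R)-3-[4-hydroxy-5-[(2R,3S)-3-hydroxy-2-methylbutanoyl]-2-methoxy-3-(3-methylbut-2-en-1-yl)-6-(triisopropylsilyloxy)phenyl]octanoate F6. Intramolecular Mitsunobu etherification (PPh3, diisopropyl azodicarboxylate) with inversion at the carbinol would close the trans-chromanone and return the route at 27.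

Step 11 (Mitsunobu etherification). The hindered, hydrogen-bonded phenol may react incompletely, and SN2′ attack or ionisation of the allylic alcohol would lower the configurational purity at C2. The fallback sets the C2 stereocentre by catalyst control and sets out from 23. Tsuji–Trost asymmetric allylic etherification with (E)-but-2-en-1-yl methyl carbonate and Pd2(dba)3·CHCl3 would be used, with the enantiomer of N,N′-(cyclohexane-1,2-diyl)bis[2-(diphenylphosphino)benzamide] that delivers the branched R ether. It returns the route at 25, no longer needs 24 and makes no new compound (F0).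

Further compounds
F1 | step 9 | methoxyethyne | COC#C
F2 | step 9 | tert-butyl (R)-3-[4-hydroxy-2-methoxy-6-(triisopropylsilyloxy)phenyl]octanoate | CCCCC[C@H](CC(=O)OC(C)(C)C)c1c(O[Si](C(C)C)(C(C)C)C(C)C)cc(O)cc1OC
F3 | step 9 | tert-butyl (R)-3-[2-methoxy-4-(2-methylbut-3-en-2-yloxy)-6-(triisopropylsilyloxy)phenyl]octanoate | CCCCC[C@H](CC(=O)OC(C)(C)C)c1c(O[Si](C(C)C)(C(C)C)C(C)C)cc(OC(C)(C)C=C)cc1OC
F4 | step 12 | tert-butyl (3R)-3-[4-hydroxy-5-(1-hydroxypropyl)-2-methoxy-3-(3-methylbut-2-en-1-yl)-6-(triisopropylsilyloxy)phenyl]octanoate (both carbinol epimers) | CCCCC[C@H](CC(=O)OC(C)(C)C)c1c(O[Si](C(C)C)(C(C)C)C(C)C)c(C(O)CC)c(O)c(CC=C(C)C)c1OC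
F5 | step 12 | tert-butyl (R)-3-[4-hydroxy-2-methoxy-3-(3-methylbut-2-en-1-yl)-5-propanoyl-6-(triisopropylsilyloxy)phenyl]octanoate | CCCCC[C@H](CC(=O)OC(C)(C)C)c1c(O[Si](C(C)C)(C(C)C)C(C)C)c(C(=O)CC)c(O)c(CC=C(C)C)c1OC
F6 | step 12 | tert-butyl (R)-3-[4-hydroxy-5-[(2R,3S)-3-hydroxy-2-methylbutanoyl]-2-methoxy-3-(3-methylbut-2-en-1-yl)-6-(triisopropylsilyloxy)phenyl]octanoate | CCCCC[C@H](CC(=O)OC(C)(C)C)c1c(O[Si](C(C)C)(C(C)C)C(C)C)c(C(=O)[C@H](C)[C@H](C)O)c(O)c(CC=C(C)C)c1OC
F0 | step 11 | none | none
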